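The ester bond between rings A and B is made late and ring A receives its two formyl groups last, so the route rests on ring B. There the neighbouring C4 chlorine and C5 methyl lie beside the C3 methoxy group, which can polarise a C4–C5 aryne. In one flask that aryne takes up methyl from CH3MgCl at C5 and chlorine from hexachloroethane at C4, completing a hexasubstituted benzene. The aryne precursor is aryl bromide 7, a methoxymethyl-protected 4-bromo-3-methoxy-2,6-dimethylphenol: bromine sits at C4, where phenol-directed bromination puts it, and the only ring hydrogen is at C5.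

Key step: step 6

Step 1
Reactants: 1 2-methylresorcinol
Product: 3 2,4-dihydroxy-3-methylbenzaldehyde, via iminium chloride 2 (not isolated)
Conditions: POCl3, DMF, MeCN, 0 °C → rt; then H2O, 50 °C
Reagents that add atoms: N,N-dimethylformamide, CN(C)C=O (formyl carbon); water, O (formyl oxygen)
Why: Vilsmeier–Haack formylation, in which the chloroiminium electrophile should attack C4 (ortho to one hydroxyl, para to the other, and equivalent to C6) and water then hydrolyses iminium 2 to the aldehyde.

Step 2
Reactants: 3 2,4-dihydroxy-3-methylbenzaldehyde
Product: 4 2-hydroxy-4-methoxy-3-methylbenzaldehyde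
Conditions: MeI (1.1 equiv), K2CO3 (1.1 equiv), acetone, rt
Reagents that add atoms: iodomethane, CI
Why: Williamson etherification, selective because the C2 hydroxyl is held in a hydrogen bond to the aldehyde and is less acidic, so one equivalent of base and iodomethane should alkylate only the C4 phenoxide.

Step 3
Reactants: 4 2-hydroxy-4-methoxy-3-methylbenzaldehyde
Product: 5 3-methoxy-2,6-dimethylphenol
Conditions: H2 (3 atm), Pd/C, AcOH, cat. HCl, rt
Reagents that add atoms: none
Why: Catalytic hydrogenolysis of an electron-rich aryl aldehyde, in which reduction to the benzylic alcohol and acid-assisted C–O hydrogenolysis (the ortho-hydroxyl and para-methoxy groups stabilise the benzylic cation) should leave a methyl group.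

Step 4
Reactants: 5 3-methoxy-2,6-dimethylphenol
Product: 6 4-bromo-3-methoxy-2,6-dimethylphenol
Conditions: NBS (1.0 equiv), MeCN, 0 °C
Reagents that add atoms: N-bromosuccinimide, O=C1CCC(=O)N1Br
Why: Electrophilic aromatic bromination, directed to C4 because it is para to the hydroxyl and ortho to the methoxy group whereas the other open position is meta to both.

Step 5
Reactants: 6 4-bromo-3-methoxy-2,6-dimethylphenol
Product: 7 1-bromo-2-methoxy-4-(methoxymethoxy)-3,5-dimethylbenzene
Conditions: MOMCl, i-Pr2NEt, CH2Cl2, 0 °C → rt
Reagents that add atoms: chloromethyl methyl ether, COCCl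
Why: O-alkylation of the phenol to a methoxymethyl acetal (protection), which removes the acidic proton before the amide and Grignard bases of the next step.

Step 6
Reactants: 7 1-bromo-2-methoxy-4-(methoxymethoxy)-3,5-dimethylbenzene; 8 methylmagnesium chloride; 9 hexachloroethane
Product: 13 1-chloro-2-methoxy-4-(methoxymethoxy)-3,5,6-trimethylbenzene, via C5 aryllithium 10 (not isolated), via C4–C5 aryne 11 (not isolated), via C4 arylmagnesium chloride 12 (not isolated)
Conditions: CH3MgCl (4 equiv), LiTMP (2.5 equiv), THF, −78 °C → rt; then C2Cl6 (6 equiv), −78 °C → rt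
Reagents that add atoms: methylmagnesium chloride 8, C[Mg]Cl; hexachloroethane 9, ClC(Cl)(Cl)C(Cl)(Cl)Cl
Why: LiTMP should remove the lone ring hydrogen at C5, which the neighbouring C4 bromine acidifies, and the metalated species 10 should lose LiBr to give aryne 11. CH3MgCl then adds across the strained triple bond (carbomagnesiation), and hexachloroethane chlorinates the resulting arylmagnesium 12 by chlorine–magnesium exchange, releasing tetrachloroethene. The closest known reaction type is the three-component coupling of 3-alkoxyarynes, Grignard reagents and electrophiles. The step closes no ring and creates no stereocenter. It needs regiocontrol in the methyl addition: the inductively withdrawing C3 methoxy group distorts the aryne so that C5 is the more electrophilic carbon and the negative charge builds up at C4 beside oxygen, where magnesium can also be chelated, which should outweigh the modest hindrance of the C6 methyl. Every other ring position is substituted and the acetal is inert to amide and Grignard bases, so no second aryne and no competing ring metalation is possible.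

Step 7
Reactants: 13 1-chloro-2-methoxy-4-(methoxymethoxy)-3,5,6-trimethylbenzene
Product: 14 4-chloro-3-methoxy-2,5,6-trimethylphenol
Conditions: 3 M HCl, MeOH, 50 °C
Reagents that add atoms: none
Why: Acid-catalysed acetal cleavage (transacetalisation to methanol), which should free the phenol while the aryl methyl ether and the aryl chloride are untouched.

Step 8
Reactants: 15 methyl orsellinate (methyl 2,4-dihydroxy-6-methylbenzoate)
Product: 16 methyl 2,4-bis(benzyloxy)-6-methylbenzoate
Conditions: BnBr (2.5 equiv), K2CO3 (3 equiv), DMF, 60 °C
Reagents that add atoms: benzyl bromide, BrCc1ccccc1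
Why: Double Williamson etherification, in which excess base in warm DMF should also alkylate the hydrogen-bonded C2 hydroxyl.

Step 9
Reactants: 16 methyl 2,4-bis(benzyloxy)-6-methylbenzoate
Product: 17 2,4-bis(benzyloxy)-6-methylbenzoic acid
Conditions: KOH, DMSO/H2O, 90 °C; acidic work-up (1 M HCl)
Reagents that add atoms: potassium hydroxide, [K+].[OH-]
Why: Saponification of a di-ortho-substituted benzoate under forcing conditions (hydroxide in aqueous DMSO), to which the benzyl ethers are stable.

Step 10
Reactants: 14 4-chloro-3-methoxy-2,5,6-trimethylphenol; 17 2,4-bis(benzyloxy)-6-methylbenzoic acid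
Product: 19 4-chloro-3-methoxy-2,5,6-trimethylphenyl 2,4-bis(benzyloxy)-6-methylbenzoate, via acyl trifluoroacetate 18 (not isolated)
Conditions: (CF3CO)2O (3 equiv), toluene, 0 °C → rt
Reagents that add atoms: none
Why: Mixed-anhydride esterification with trifluoroacetic anhydride, in which the electron-rich hindered acid forms acyl trifluoroacetate 18 that ionises to a small linear acylium ion able to acylate the flanked phenol, while the fully substituted ring B cannot be C-acylated.

Step 11
Reactants: 19 4-chloro-3-methoxy-2,5,6-trimethylphenyl 2,4-bis(benzyloxy)-6-methylbenzoate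
Product: 20 4-chloro-3-methoxy-2,5,6-trimethylphenyl 2,4-dihydroxy-6-methylbenzoate
Conditions: H2 (1 atm), Pd/C, EtOAc, rt
Reagents that add atoms: none
Why: Hydrogenolysis of the two benzyl ethers, run neutral, base-free and at low pressure so that the hindered, electron-rich aryl chloride and the aryl ester should survive.

Step 12
Reactants: 20 4-chloro-3-methoxy-2,5,6-trimethylphenyl 2,4-dihydroxy-6-methylbenzoate
Product: 22 4-chloro-3-methoxy-2,5,6-trimethylphenyl 3,5-diformyl-2,4-dihydroxy-6-methylbenzoate (target), via bis(chloromethoxymethyl) arene 21 (not isolated)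
Conditions: Cl2CHOCH3 (6 equiv), TiCl4 (8 equiv), CH2Cl2, 0 °C → rt; then 1 M HCl
Reagents that add atoms: dichloromethyl methyl ether, COC(Cl)Cl (both formyl carbons); water, O (formyl oxygens)
Why: Rieche formylation, in which the titanium-bound phenoxides direct the electrophile to C3 and C5, the only open positions of the resorcinol ring A, and aqueous acid hydrolyses the α-chloro ethers of 21 to the two aldehydes; ring B has no free position.

Compound list
1 | 2-methylresorcinol | Cc1c(O)cccc1O | starting material
2 | (2,4-dihydroxy-3-methylbenzylidene)dimethyliminium chloride | C[N+](C)=Cc1ccc(O)c(C)c1O.[Cl-] | intermediate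
3 | 2,4-dihydroxy-3-methylbenzaldehyde | O=Cc1ccc(O)c(C)c1O | intermediate
4 | 2-hydroxy-4-methoxy-3-methylbenzaldehyde | COc1ccc(C=O)c(O)c1C | intermediate
5 | 3-methoxy-2,6-dimethylphenol | COc1ccc(C)c(O)c1C | intermediate
6 | 4-bromo-3-methoxy-2,6-dimethylphenol | COc1c(Br)cc(C)c(O)c1C | intermediate
7 | 1-bromo-2-methoxy-4-(methoxymethoxy)-3,5-dimethylbenzene | COCOc1c(C)c(OC)c(Br)cc1C | intermediate
8 | methylmagnesium chloride | C[Mg]Cl | starting material
9 | hexachloroethane | ClC(Cl)(Cl)C(Cl)(Cl)Cl | starting material
10 | [2-bromo-3-methoxy-5-(methoxymethoxy)-4,6-dimethylphenyl]lithium (drawn as the lithium species) | COCOc1c(C)c(OC)c(Br)c([Li])c1C | intermediate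
11 | 3-methoxy-5-(methoxymethoxy)-4,6-dimethyl-1,2-didehydrobenzene (aryne) | COCOC1=C(C)C#CC(OC)=C1C | intermediate
12 | [2-methoxy-4-(methoxymethoxy)-3,5,6-trimethylphenyl]magnesium chloride | COCOc1c(C)c(OC)c([Mg]Cl)c(C)c1C | intermediate
13 | 1-chloro-2-methoxy-4-(methoxymethoxy)-3,5,6-trimethylbenzene | COCOc1c(C)c(OC)c(Cl)c(C)c1C | intermediate
14 | 4-chloro-3-methoxy-2,5,6-trimethylphenol | COc1c(C)c(O)c(C)c(C)c1Cl | intermediate
15 | methyl orsellinate (methyl 2,4-dihydroxy-6-methylbenzoate) | COC(=O)c1c(C)cc(O)cc1O | starting material
16 | methyl 2,4-bis(benzyloxy)-6-methylbenzoate | COC(=O)c1c(C)cc(OCc2ccccc2)cc1OCc1ccccc1 | intermediate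
17 | 2,4-bis(benzyloxy)-6-methylbenzoic acid | OC(=O)c1c(C)cc(OCc2ccccc2)cc1OCc1ccccc1 | intermediate
18 | 2,4-bis(benzyloxy)-6-methylbenzoic trifluoroacetic anhydride | Cc1cc(OCc2ccccc2)cc(OCc2ccccc2)c1C(=O)OC(=O)C(F)(F)F | intermediate
19 | 4-chloro-3-methoxy-2,5,6-trimethylphenyl 2,4-bis(benzyloxy)-6-methylbenzoate | COc1c(C)c(OC(=O)c2c(C)cc(OCc3ccccc3)cc2OCc2ccccc2)c(C)c(C)c1Cl | intermediate
20 | 4-chloro-3-methoxy-2,5,6-trimethylphenyl 2,4-dihydroxy-6-methylbenzoate | COc1c(C)c(OC(=O)c2c(C)cc(O)cc2O)c(C)c(C)c1Cl | intermediate
21 | 4-chloro-3-methoxy-2,5,6-trimethylphenyl 3,5-bis[chloro(methoxy)methyl]-2,4-dihydroxy-6-methylbenzoate (diastereomer mixture, both centres lost on hydrolysis) | COc1c(C)c(OC(=O)c2c(C)c(C(Cl)OC)c(O)c(C(Cl)OC)c2O)c(C)c(C)c1Cl | intermediate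
22 | 4-chloro-3-methoxy-2,5,6-trimethylphenyl 3,5-diformyl-2,4-dihydroxy-6-methylbenzoate | COc1c(C)c(OC(=O)c2c(C)c(C=O)c(O)c(C=O)c2O)c(C)c(C)c1Cl | target

Total step count: 12.
Longest linear sequence: 10 steps (steps 1 to 7, then 10 to 12, from 2-methylresorcinol); steps 8 and 9 form the short ring A branch.

Steps most likely to fail

Step 6. The hindered C5 hydrogen may be removed too slowly for the aryne to form cleanly, the amide may capture the aryne in place of the methyl nucleophile, or some methyl may be delivered to C4. The fallback installs the same two substituents without an aryne and sets out from phenol 5. N-Chlorosuccinimide in MeCN should chlorinate para to the hydroxyl and give 4-chloro-3-methoxy-2,6-dimethylphenol F1. Br2 in AcOH should then brominate the last open ring position, which is activated by an ortho and a para methyl group, to give 3-bromo-4-chloro-5-methoxy-2,6-dimethylphenol F2. Suzuki–Miyaura methylation with trimethylboroxine, Pd(dppf)Cl2 and K2CO3 in dioxane/H2O at 90 °C should replace only the bromine, since the flanked, electron-rich C–Cl bond is far slower in oxidative addition. This comes back to the route at phenol 14, so steps 4 to 7 are bypassed.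

Step 12. After the first formyl group has entered, titanium chelation and the new acceptor may deactivate ring A so that the second formylation stalls. The fallback changes the C1 donor and the mechanism to a Duff reaction. It sets out from 20, which is heated with hexamethylenetetramine (4 equiv) in CF3CO2H at 90 °C and then hydrolysed with aqueous HCl. Iminium aminoalkylation followed by internal hydride transfer is known to drive ester-bearing phenols to dialdehydes. It comes back to the route at target 22 and makes no new isolable compound (F0).

Step 10. O-Acylation of the doubly flanked phenol may be outrun by trifluoroacetylation of the phenol or by attack of the acylium ion on the electron-rich ring of a second molecule of acid. The fallback separates activation from coupling and sets out from acid 17 and phenol 14. Oxalyl chloride with catalytic DMF in CH2Cl2 should give 2,4-bis(benzyloxy)-6-methylbenzoyl chloride F3. NaH in THF should convert 14 into sodium 4-chloro-3-methoxy-2,5,6-trimethylphenoxide F4. Combining the two in THF (rt → reflux) should give the ester, so the fallback comes back to the route at 19.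

Further compounds
F1 | step 6 | 4-chloro-3-methoxy-2,6-dimethylphenol | COc1c(Cl)cc(C)c(O)c1C
F2 | step 6 | 3-bromo-4-chloro-5-methoxy-2,6-dimethylphenol | COc1c(Cl)c(Br)c(C)c(O)c1C
F0 | step 12 | none | none
F3 | step 10 | 2,4-bis(benzyloxy)-6-methylbenzoyl chloride | Cc1cc(OCc2ccccc2)cc(OCc2ccccc2)c1C(Cl)=O
F4 | step 10 | sodium 4-chloro-3-methoxy-2,5,6-trimethylphenoxide | [Na+].[O-]c1c(C)c(OC)c(Cl)c(C)c1C
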